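Late rows are where a slow flask shows itself. You are watching starting material and reagent become product under free catalyst, and the last dawn reading, 9.1%, stands far above the scatter of 1 percentage point, while the first, 0.9%, is less than it.

- spring (time / h: product / %): 0.250: 0; 0.667: 0; 1.33: 0.5; 2.00: 0; 3.00: 3.3; 4.00: 3.2
- dawn (time / min: product / %): 8.00: 0.9; 20.0: 4.6; 40.0: 3.0; 60.0: 5.1; 80.0: 7.1; 120: 9.1

(each reading ± 1 percentage point)

common to all: free catalyst 10 mM
- spring: starting material 2 M; reagent 1.4 M; temperature 0 °C; run made earlier
- dawn: starting material 2 M; reagent 1.4 M; temperature 20 °C; run made earlier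
- Monday's: starting material 2.0 M; reagent 2.10 M; temperature 5 °C; time 6.0 h
- Friday's: starting material 2.0 M; reagent 2.10 M; temperature 20 °C; time 6.0 h
- Sunday's: starting material 2.0 M; reagent 2.10 M; temperature 35 °C; time 6.0 h
- Thursday's: starting material 2.0 M; reagent 2.10 M; at 35 °C until 80 min, from then on at 5 °C; time 6.0 h

- the flask with the highest amount of product, in percent of the starting material charged ("all alike" if they lie within 1.5 percentage points) (Monday's / Friday's / Sunday's / Thursday's / all alike)
- final product, as a percentage of the starting material charged, in Monday's
- final product, as a percentage of the starting material charged, in Friday's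
- final product, as a percentage of the starting material charged, in Sunday's
- final product, as a percentage of the starting material charged, in Thursday's

The last row of each table gives product made; turn it into what is left, one minus the reading as a fraction of the starting material charged. The dawn table gives 0.0477 h⁻¹ for the clock, the natural logarithm of one over the fraction of starting material left, divided by the time; it is a pseudo-first-order constant. The spring table's last row gives 0.00813 h⁻¹, so the clock grows by a factor of 5.87 from 0 °C to 20 °C. That factor is a reading, with the scatter at a third of the spring value.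

My own reckoning holds the clock constant through a run and scales it in proportion to reagent, by 1.50. Friday's then runs at 0.0716 h⁻¹. Going from 20 °C to 35 °C, or down to 5 °C, takes that temperature factor to the power 0.750, which is 3.77. So Sunday's runs at 0.270 h⁻¹, faster than Monday's at 0.0190 h⁻¹.

Logarithms add, which helps with Thursday's: the stretch at 35 °C contributes 0.360, more than the 0.0886 of the stretch at 5 °C. I therefore expect product of 10.8% in Monday's, 34.9% in Friday's, 80.2% in Sunday's and 36.1% in Thursday's.

The forecast names Sunday's, with 10%, 28%, 55% and 27% in that order, on this ground: “Both reactants deplete almost equally, so I use roughly second-order decay”. For Sunday's it stands below my figure.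

The flasks give 8.09%, 34.0%, 75.6% and 35.8%, so Sunday's holds the most product.

    starting material + catalyst intermediate B ⇌ catalyst intermediate C (K = 0.430 L mol⁻¹, k = 0.0230 L mol⁻¹ s⁻¹, Ea = 53.0 kJ mol⁻¹, ΔH = −10.0 kJ mol⁻¹)
    catalyst intermediate A ⇌ catalyst intermediate B (K = 0.360, k = 0.140 s⁻¹, Ea = 79.0 kJ mol⁻¹, ΔH = 6.00 kJ mol⁻¹)
    catalyst intermediate C → free catalyst + product (k = 5.00 s⁻¹, Ea = 73.0 kJ mol⁻¹)
    reagent + free catalyst ⇌ catalyst intermediate A (K = 0.290 L mol⁻¹, k = 0.0130 L mol⁻¹ s⁻¹, Ea = 64.0 kJ mol⁻¹, ΔH = 25.0 kJ mol⁻¹)
    (constants at 20 °C)

In Thursday's, starting material goes from 67.9% at 1.33 h, the change of temperature, to 64.2% at 6.00 h, a clock of 0.0117 h⁻¹, below the reckoned 0.0190 h⁻¹. For a flask like Sunday's kept at 10 °C, Friday's clock divided by the square root of the temperature factor gives 0.0295 h⁻¹, hence 83.8% left; that flask holds 86% of its starting material.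

The readings were computed with constants of no real substance, and the scatter is random.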